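**Retrosynthetic overview**
- Target ⇐ light-induced removal of a chiral 1-(2-nitrophenyl)ethyl group from the C3 acetal oxygen (the C3–O bond is never broken, so 3R is kept) ⇐ Mitsunobu coupling of a 6-(hydroxymethyl)phthalide with rhizonic acid (ring A, from bought methyl 2,4-dihydroxy-3,6-dimethylbenzoate).
- C6–CH2OH ⇐ boron-templated ortho-hydroxymethylation of the 7-phenol.
- (3R)-acetal ⇐ acid equilibration and silica separation of the two C3 epimers of the chiral acetal.
- Rings B and C together ⇐ one-pot [4+2] benzannulation of Brassard's diene with tert-butyl 4,4-diethoxybut-2-ynoate, then cationic lactonisation and acetal exchange with the chiral alcohol.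
- Ring order: ring A is bought; ring B (benzene), then ring C (lactone acetal), form in the same flask.

Assumption: C3 is a lactol carbon that can epimerise through the ring-opened 2-formylbenzoic acid, so it is held as a configurationally stable acetal until the last step, and the free (3R)-lactol is released and handled only under neutral, aprotic, cold conditions and stored as a solid.

Numbering used: 2-benzofuran-1(3H)-one (C1 lactone carbonyl, C3 lactol carbon, C5 OMe, C6 CH2O, C7 OH).

**Step 1**
Reactants: 1 methyl (2E)-3-methoxybut-2-enoate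
Product: 3 (1E)-1,3-dimethoxy-1-(trimethylsilyloxy)buta-1,3-diene, via lithium dienolate 2 (not isolated)
Conditions: LiN(iPr)2, THF, –78 °C; Me3SiCl, –78 °C → rt; non-aqueous work-up, distil
Reagents that add atoms: chlorotrimethylsilane (C[Si](C)(C)Cl)
Why: γ-Deprotonation of the vinylogous carbonate and O-silylation of the extended enolate (silyl ketene acetal formation, Brassard's diene).

**Step 2**
Reactants: 4 3,3-diethoxyprop-1-yne
Product: 6 tert-butyl 4,4-diethoxybut-2-ynoate, via lithium acetylide 5 (not isolated)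
Conditions: n-BuLi, THF, –78 °C; Boc2O, –78 → 0 °C; H2O
Reagents that add atoms: di-tert-butyl dicarbonate (CC(C)(C)OC(=O)OC(=O)OC(C)(C)C)
Why: Deprotonation of the terminal alkyne and C-acylation of the lithium acetylide by Boc2O.

**Step 3**
Reactants: 3 (1E)-1,3-dimethoxy-1-(trimethylsilyloxy)buta-1,3-diene; 6 tert-butyl 4,4-diethoxybut-2-ynoate; 7 (1S)-1-(2-nitrophenyl)ethan-1-ol
Product: 11 (3RS)-7-hydroxy-5-methoxy-3-[(1S)-1-(2-nitrophenyl)ethoxy]-2-benzofuran-1(3H)-one (both C3 epimers), via cycloadduct 8 (not isolated), via phenol ester 9 (not isolated), via 3-ethoxyphthalide 10 (not isolated)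
Conditions: 3 (1.5 equiv), PhMe (2 M), 110 °C, sealed, 36 h; then 7 (1.3 equiv), TsOH·H2O (0.2 equiv), 60 °C → reflux with slow distillation (–EtOH), amber glass; short SiO2 plug
Reagents that add atoms: none
Why: Proposed new method: the diene adds with its CH2 terminus to the acetal-bearing β-carbon of the alkynoate (Brassard-type Diels–Alder benzannulation, the closest known reaction) and loss of MeOSiMe3 aromatises ring B; acid then ionises the diethyl acetal, the ortho tert-butyl ester captures the oxocarbenium ion and expels isobutene to close ring C (known cationic lactonisation of tert-butyl esters), and distilling out ethanol drives exchange with alcohol 7 (known acid-catalysed exchange of 3-alkoxyphthalides), so C3 is formed under thermodynamic control as a near-equal pair of epimers that is resolved in step 4.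

**Step 4**
Reactants: 11 (3RS)-7-hydroxy-5-methoxy-3-[(1S)-1-(2-nitrophenyl)ethoxy]-2-benzofuran-1(3H)-one (both C3 epimers)
Product: 12 (3R)-7-hydroxy-5-methoxy-3-[(1S)-1-(2-nitrophenyl)ethoxy]-2-benzofuran-1(3H)-one
Conditions: SiO2 chromatography (collect the 3R diastereomer); the (3S)-rich remainder of 11: TsOH·H2O (0.1 equiv), 4 Å MS, PhMe, 60 °C, then SiO2 again (two recycles); amber glass
Reagents that add atoms: none
Why: Acid-catalysed epimerisation of a 3-alkoxyphthalide through its phthalidyl oxocarbenium ion (thermodynamic acetal equilibration) returns the separated (3S) component of 11 to the near 1:1 mixture, so repeated silica separation of the two diastereomers converges the material on (3R)-12, whose C3 configuration is assigned by X-ray crystallography, while the (1′S) centre cannot ionise because the ortho nitro group destabilises that benzylic cation.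

**Step 5**
Reactants: 12 (3R)-7-hydroxy-5-methoxy-3-[(1S)-1-(2-nitrophenyl)ethoxy]-2-benzofuran-1(3H)-one
Product: 14 (3R)-7-hydroxy-6-(hydroxymethyl)-5-methoxy-3-[(1S)-1-(2-nitrophenyl)ethoxy]-2-benzofuran-1(3H)-one, via benzodioxaborin 13 (not isolated)
Conditions: PhB(OH)2, (CH2O)n, EtCO2H (cat.), PhMe, reflux (Dean–Stark), amber glass; then pinacol, THF, rt
Reagents that add atoms: paraformaldehyde, as formaldehyde (C=O)
Why: Nagata ortho-hydroxymethylation: the aryl phenylboronate delivers formaldehyde intramolecularly to the only free ortho carbon (C6), so C4 is untouched, and the weak acid does not ionise the C3 acetal, so C3 stays R.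

**Step 6**
Reactants: 15 methyl 2,4-dihydroxy-3,6-dimethylbenzoate
Product: 17 2-hydroxy-4-methoxy-3,6-dimethylbenzoic acid (rhizonic acid), via methyl rhizonate 16 (not isolated)
Conditions: MeI (1.05 equiv), K2CO3, DMSO, rt; then KOH, H2O, 90 °C; HCl (aq.), 0 °C
Reagents that add atoms: iodomethane (CI); potassium hydroxide ([K+].[OH-])
Why: The non-chelated 4-OH is the more acidic phenol and is methylated selectively (Williamson ether synthesis), hot aqueous KOH then saponifies the hindered ester, and cold acidification avoids decarboxylation.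

**Step 7**
Reactants: 14 (3R)-7-hydroxy-6-(hydroxymethyl)-5-methoxy-3-[(1S)-1-(2-nitrophenyl)ethoxy]-2-benzofuran-1(3H)-one; 17 2-hydroxy-4-methoxy-3,6-dimethylbenzoic acid
Product: 18 {(3R)-7-hydroxy-5-methoxy-3-[(1S)-1-(2-nitrophenyl)ethoxy]-1-oxo-1,3-dihydro-2-benzofuran-6-yl}methyl 2-hydroxy-4-methoxy-3,6-dimethylbenzoate
Conditions: 17 (1.3 equiv), PPh3, DIAD, THF, 0 °C → rt, amber glass
Reagents that add atoms: none
Why: Mitsunobu esterification: the primary benzylic alcohol is activated as its oxyphosphonium ion and displaced by the carboxylate of the hindered but acidic salicylic acid 17, while the hydrogen-bonded phenols and the C3 acetal do not react.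

**Step 8**
Reactants: 18 {(3R)-7-hydroxy-5-methoxy-3-[(1S)-1-(2-nitrophenyl)ethoxy]-1-oxo-1,3-dihydro-2-benzofuran-6-yl}methyl 2-hydroxy-4-methoxy-3,6-dimethylbenzoate
Product: 19 [(3R)-3,7-dihydroxy-5-methoxy-1-oxo-1,3-dihydro-2-benzofuran-6-yl]methyl 2-hydroxy-4-methoxy-3,6-dimethylbenzoate (target)
Conditions: hν (365 nm), degassed MeCN, 0 °C; fast chromatography on neutral SiO2, crystallise
Reagents that add atoms: none
Why: o-Nitrobenzyl-type photodeprotection (known for 2-nitrobenzyl glycosides): the excited nitro group abstracts the benzylic hydrogen of the auxiliary and the resulting hemiketal collapses to the nitroso ketone and the free lactol, so only the O–C(auxiliary) bond breaks and the (3R) C3–O bond is retained under neutral, aprotic conditions.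

**Compound list**
1 | methyl (2E)-3-methoxybut-2-enoate | CO/C(C)=C/C(=O)OC | starting material
2 | lithium 1,3-dimethoxybuta-1,3-dien-1-olate | [Li]OC(OC)=CC(=C)OC | intermediate
3 | (1E)-1,3-dimethoxy-1-(trimethylsilyloxy)buta-1,3-diene | C=C(OC)/C=C(\OC)O[Si](C)(C)C | intermediate
4 | 3,3-diethoxyprop-1-yne | C#CC(OCC)OCC | starting material
5 | (3,3-diethoxyprop-1-yn-1-yl)lithium | [Li]C#CC(OCC)OCC | intermediate
6 | tert-butyl 4,4-diethoxybut-2-ynoate | CCOC(OCC)C#CC(=O)OC(C)(C)C | intermediate
7 | (1S)-1-(2-nitrophenyl)ethan-1-ol | C[C@H](O)c1ccccc1[N+](=O)[O-] | starting material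
8 | tert-butyl 2-(diethoxymethyl)-4,6-dimethoxy-6-(trimethylsilyloxy)cyclohexa-1,4-diene-1-carboxylate (racemic) | CCOC(OCC)C1=C(C(=O)OC(C)(C)C)C(OC)(O[Si](C)(C)C)C=C(OC)C1 | intermediate
9 | tert-butyl 2-(diethoxymethyl)-6-hydroxy-4-methoxybenzoate | CCOC(OCC)c1cc(OC)cc(O)c1C(=O)OC(C)(C)C | intermediate
10 | 3-ethoxy-7-hydroxy-5-methoxy-2-benzofuran-1(3H)-one (racemic) | CCOC1OC(=O)c2c(O)cc(OC)cc21 | intermediate
11 | (3RS)-7-hydroxy-5-methoxy-3-[(1S)-1-(2-nitrophenyl)ethoxy]-2-benzofuran-1(3H)-one (both C3 epimers) | COc1cc2c(c(O)c1)C(=O)OC2O[C@@H](C)c1ccccc1[N+](=O)[O-] | intermediate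
12 | (3R)-7-hydroxy-5-methoxy-3-[(1S)-1-(2-nitrophenyl)ethoxy]-2-benzofuran-1(3H)-one | COc1cc2c(c(O)c1)C(=O)O[C@H]2O[C@@H](C)c1ccccc1[N+](=O)[O-] | intermediate
13 | cyclic phenylboronate of 14 (2-phenyl-4H-1,3,2-benzodioxaborin spanning O7 and the 6-CH2O group, 3R, 1′S) | COc1cc2c(c3OB(c4ccccc4)OCc13)C(=O)O[C@H]2O[C@@H](C)c1ccccc1[N+](=O)[O-] | intermediate
14 | (3R)-7-hydroxy-6-(hydroxymethyl)-5-methoxy-3-[(1S)-1-(2-nitrophenyl)ethoxy]-2-benzofuran-1(3H)-one | COc1cc2c(c(O)c1CO)C(=O)O[C@H]2O[C@@H](C)c1ccccc1[N+](=O)[O-] | intermediate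
15 | methyl 2,4-dihydroxy-3,6-dimethylbenzoate | COC(=O)c1c(C)cc(O)c(C)c1O | starting material
16 | methyl 2-hydroxy-4-methoxy-3,6-dimethylbenzoate | COC(=O)c1c(C)cc(OC)c(C)c1O | intermediate
17 | 2-hydroxy-4-methoxy-3,6-dimethylbenzoic acid | COc1cc(C)c(C(=O)O)c(O)c1C | intermediate
18 | {(3R)-7-hydroxy-5-methoxy-3-[(1S)-1-(2-nitrophenyl)ethoxy]-1-oxo-1,3-dihydro-2-benzofuran-6-yl}methyl 2-hydroxy-4-methoxy-3,6-dimethylbenzoate | COc1cc(C)c(C(=O)OCc2c(OC)cc3c(c2O)C(=O)O[C@H]3O[C@@H](C)c2ccccc2[N+](=O)[O-])c(O)c1C | intermediate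
19 | [(3R)-3,7-dihydroxy-5-methoxy-1-oxo-1,3-dihydro-2-benzofuran-6-yl]methyl 2-hydroxy-4-methoxy-3,6-dimethylbenzoate | COc1cc(C)c(C(=O)OCc2c(OC)cc3c(c2O)C(=O)O[C@H]3O)c(O)c1C | target

**Totals**
Total step count: 8. Longest linear sequence: 6 (steps 1 → 3 → 4 → 5 → 7 → 8; the branch from step 2 is equally long).

**Steps most likely to fail**

Step 3. The alkynoate is hindered and only singly activated, so the thermal cycloaddition may be slow, and the one-pot lactonisation and exchange may stall at 10. The fallback sets out from 4 and 3. Lithiated 4 is formylated (n-BuLi, then DMF) to 4,4-diethoxybut-2-ynal F1, a far more reactive dienophile of the same polarity. Cycloaddition with 3 at 0–25 °C without Lewis acid and mild acid aromatisation gives 2-(diethoxymethyl)-6-hydroxy-4-methoxybenzaldehyde F2. Chlorite oxidation (NaClO2, NaH2PO4, 2-methylbut-2-ene) gives 2-(diethoxymethyl)-6-hydroxy-4-methoxybenzoic acid F3. Heating F3 with 7 and TsOH·H2O in toluene (Dean–Stark) closes the lactone acetal, and the route is rejoined at 11.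

Step 5. The phenol is hydrogen-bonded to the lactone carbonyl and flanked by OMe, so boronate formation or formaldehyde transfer may be sluggish. The fallback sets out from 12. Magnesium-phenoxide ortho-formylation (MgCl2, Et3N, (CH2O)n, MeCN, reflux) gives (3R)-6-formyl-7-hydroxy-5-methoxy-3-[(1S)-1-(2-nitrophenyl)ethoxy]-2-benzofuran-1(3H)-one F4. NaBH4 (THF–MeOH, –20 °C) then reduces only the aldehyde, and the route is rejoined at 14.

Step 7. Activation of an o-hydroxybenzyl alcohol can give o-quinone methide oligomers or phenol alkylation instead of the ester. The fallback sets out from 12. Ortho-aminomethylation with CH2=NMe2+ I– (Et3N, CH2Cl2) gives (3R)-6-[(dimethylamino)methyl]-7-hydroxy-5-methoxy-3-[(1S)-1-(2-nitrophenyl)ethoxy]-2-benzofuran-1(3H)-one F5. Heating F5 with acid 17 in toluene under a nitrogen sweep expels Me2NH, the o-quinone methide is captured by the carboxylic acid, and the route is rejoined at 18.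

**Further compounds**
F1 | step 3 | 4,4-diethoxybut-2-ynal | CCOC(OCC)C#CC=O
F2 | step 3 | 2-(diethoxymethyl)-6-hydroxy-4-methoxybenzaldehyde | CCOC(OCC)c1cc(OC)cc(O)c1C=O
F3 | step 3 | 2-(diethoxymethyl)-6-hydroxy-4-methoxybenzoic acid | CCOC(OCC)c1cc(OC)cc(O)c1C(=O)O
F4 | step 5 | (3R)-6-formyl-7-hydroxy-5-methoxy-3-[(1S)-1-(2-nitrophenyl)ethoxy]-2-benzofuran-1(3H)-one | COc1cc2c(c(O)c1C=O)C(=O)O[C@H]2O[C@@H](C)c1ccccc1[N+](=O)[O-]
F5 | step 7 | (3R)-6-[(dimethylamino)methyl]-7-hydroxy-5-methoxy-3-[(1S)-1-(2-nitrophenyl)ethoxy]-2-benzofuran-1(3H)-one | COc1cc2c(c(O)c1CN(C)C)C(=O)O[C@H]2O[C@@H](C)c1ccccc1[N+](=O)[O-]
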